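**Retrosynthetic overview**
- The strategy rests on the tetrahydrofuran ring (O1, C2, C3, C4, C5). C2 is a benzylic C–H carbon bonded to O1 and to the guaiacyl ring, and it stands next to C3, whose CH2OH can be carried as an ester on a diazo carbon.
- Key disconnection C2–C3: a rhodium carbene at C3 inserts into the benzylic C–H of a 4-benzyloxy-3-methoxybenzyl (vanillyl) ether. This closes the only ring made in the route, and equilibration at C3 then gives the all-trans ester.
- The α-diazo tert-butyl ester comes from the parent ester by deacylative diazo transfer; O1–C2 is made before that by imidate benzylation of the C5 primary alcohol.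
- C4 and the side-chain carbinol come from an Evans syn aldol of a succinate half-ester imide with 3,4-bis(benzyloxy)benzaldehyde; reductive removal of the auxiliary unveils C5.
- End game: reduction of the C3 ester, desilylation, hydrogenolysis of three benzyl ethers.

Key step: step 8

Assumption: Rh2(PTTL)4 is used as the enantiomer whose facial preference is matched with the C4-controlled chair-like closure; the substrate bias alone points to the same C2 configuration.

**Route**

Step 1
Reactants: 1 4-tert-butoxy-4-oxobutanoic acid (mono-tert-butyl succinate); 2 (R)-4-benzyl-1,3-oxazolidin-2-one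
Product: 4 tert-butyl 4-[(4R)-4-benzyl-2-oxo-1,3-oxazolidin-3-yl]-4-oxobutanoate, via mixed pivalic anhydride 3 (not isolated)
Conditions: PivCl, Et3N, THF, −20 °C; then 2, LiCl, −20 °C → rt
Reagents that add atoms: none
Why: N-acylation of the oxazolidinone through a mixed anhydride, in which the oxazolidinone attacks the unhindered succinyl carbonyl and not the pivaloyl carbonyl; no stereocenter is formed.

Step 2
Reactants: 4 tert-butyl 4-[(4R)-4-benzyl-2-oxo-1,3-oxazolidin-3-yl]-4-oxobutanoate; 5 3,4-bis(benzyloxy)benzaldehyde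
Product: 8 tert-butyl (3R,4R)-3-{[(4R)-4-benzyl-2-oxo-1,3-oxazolidin-3-yl]carbonyl}-4-[3,4-bis(benzyloxy)phenyl]-4-hydroxybutanoate (syn aldol adduct), via Z-boron enolate 6 (not isolated), via boron aldolate 7 (not isolated)
Conditions: Bu2BOTf, i-Pr2NEt, CH2Cl2, −78 → 0 °C; 5, −78 → 0 °C; pH 7 phosphate buffer, MeOH, 30% H2O2, 0 °C
Reagents that add atoms: none
Why: Evans syn aldol reaction, in which the Z-dibutylboron enolate of the imide reacts through a closed chair transition state on the face away from the benzyl group of the (R)-auxiliary and so sets both the future C4 and the carbinol carbon as the syn (3R,4R) pair, while the tert-butyl ester neither enolises nor lactonises.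

Step 3
Reactants: 8 syn aldol adduct
Product: 9 tert-butyl (3R,4R)-3-{[(4R)-4-benzyl-2-oxo-1,3-oxazolidin-3-yl]carbonyl}-4-[3,4-bis(benzyloxy)phenyl]-4-[(tert-butyldimethylsilyl)oxy]butanoate
Conditions: TBSOTf, 2,6-lutidine, CH2Cl2, −78 → −20 °C
Reagents that add atoms: tert-butyldimethylsilyl trifluoromethanesulfonate, CC(C)(C)[Si](C)(C)OS(=O)(=O)C(F)(F)F
Why: Silylation of the hindered secondary benzylic alcohol with a silyl triflate, which blocks retro-aldol cleavage and later O–H insertion; the low temperature and short contact time spare the tert-butyl ester.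

Step 4
Reactants: 9 silylated aldol imide
Product: 10 tert-butyl (3S,4R)-4-[3,4-bis(benzyloxy)phenyl]-4-[(tert-butyldimethylsilyl)oxy]-3-(hydroxymethyl)butanoate
Conditions: LiBH4, MeOH (1 equiv), THF, 0 °C
Reagents that add atoms: none
Why: Reductive cleavage of the N-acyl oxazolidinone by borohydride, which attacks the activated exocyclic imide carbonyl in preference to the tert-butyl ester and gives the primary alcohol that becomes C5–O1; the stereocenter is untouched and its descriptor changes from R to S only because the CIP priorities change.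

Step 5
Reactants: 11 [4-(benzyloxy)-3-methoxyphenyl]methanol
Product: 12 4-(benzyloxy)-3-methoxybenzyl 2,2,2-trichloroacetimidate
Conditions: Cl3CCN, DBU (10 mol%), CH2Cl2, 0 °C; used at once after filtration through Et3N-deactivated silica
Reagents that add atoms: trichloroacetonitrile, ClC(Cl)(Cl)C#N
Why: Base-catalysed addition of the benzylic alcohol to trichloroacetonitrile (trichloroacetimidate formation), the standard activation of an electron-rich benzyl alcohol for acid-catalysed benzyl transfer.

Step 6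
Reactants: 10 hydroxy ester; 12 vanillyl trichloroacetimidate
Product: 13 tert-butyl (3S,4R)-3-({[4-(benzyloxy)-3-methoxybenzyl]oxy}methyl)-4-[3,4-bis(benzyloxy)phenyl]-4-[(tert-butyldimethylsilyl)oxy]butanoate
Conditions: CSA (5 mol%), 4 Å MS, CH2Cl2, 0 °C → rt
Reagents that add atoms: none
Why: Acid-catalysed benzylation with a trichloroacetimidate, in which the 4-alkoxybenzyl imidate ionises under mild Brønsted acid and is captured by the primary alcohol, so that no alkoxide is formed that could lactonise onto the ester or trigger silyl migration.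

Step 7
Reactants: 13 vanillyl ether ester
Product: 15 tert-butyl (3S,4R)-3-({[4-(benzyloxy)-3-methoxybenzyl]oxy}methyl)-4-[3,4-bis(benzyloxy)phenyl]-4-[(tert-butyldimethylsilyl)oxy]-2-diazobutanoate, via α-trifluoroacetyl ester 14 (not isolated)
Conditions: LiN(SiMe3)2, THF, −78 °C; CF3CO2CH2CF3, −78 °C; aq. NH4Cl; then MsN3, Et3N, H2O (1 equiv), MeCN, rt
Reagents that add atoms: methanesulfonyl azide, CS(=O)(=O)N=[N+]=[N-]
Why: Detrifluoroacetylative diazo transfer (a deacylative Regitz-type diazo transfer), in which Claisen trifluoroacetylation of the ester enolate activates C3 so that the sulfonyl azide delivers N2 with loss of the trifluoroacetyl group; the enolate sits at C3 with no β-leaving group, so C4 and the carbinol carbon are not disturbed.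

Step 8
Reactants: 15 α-diazo tert-butyl ester
Product: 17 tert-butyl (2S,3S,4S)-2-[4-(benzyloxy)-3-methoxyphenyl]-4-{(R)-[3,4-bis(benzyloxy)phenyl][(tert-butyldimethylsilyl)oxy]methyl}oxolane-3-carboxylate (all-trans tetrahydrofuran ester), via all-cis C3-epimeric ester 16 (not isolated)
Conditions: Rh2(PTTL)4, dirhodium tetrakis[N-phthaloyl-tert-leucinate] (2 mol%, the enantiomer matched with 15), toluene, −78 → −40 °C, slow addition of 15; then KOtBu (0.3 equiv), THF/t-BuOH, 0 °C → rt
Reagents that add atoms: none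
Why: The dirhodium tetracarboxylate decomposes the diazo ester with loss of N2 to an electrophilic rhodium carbene at C3, which inserts in a concerted three-centre fashion into the benzylic C2–H of the vanillyl ether and forms C2–C3; the closest known reaction type is the dirhodium-catalysed intramolecular 1,5 C–H insertion of α-alkyl-α-diazo esters next to an ether oxygen, which gives tetrahydrofuran-3-carboxylates and 2-aryl-2,3-dihydrobenzofuran-3-carboxylates. The tetrahydrofuran (O1, C2, C3, C4, C5) closes by C2–C3 bond formation through the five-membered 1,5-insertion transition state, and no other C–H bond stands in a 1,5 relationship to the carbene carbon. C2 is set under control of the C4 stereocenter: in the chair-like transition state the guaiacyl group at C2 and the bulky silyloxybenzyl group at C4 both lie pseudo-equatorial, which should give the 2,4-cis ring (C2 S), and the chiral carboxylate ligands are chosen to reinforce this sense. C3 is first set kinetically (the ester is expected to emerge cis to the C2 aryl group, as is usual for this catalyst family) and is then corrected in the same flask by KOtBu-mediated enolate equilibration to the ester that is trans to both neighbours. The step needs insertion to win over 1,2-hydride migration from C4–H and over ylide formation; the C2–H bond, activated by O1 and by the electron-rich aryl ring, together with bulky carboxylate ligands at low temperature and the silyl protection of the carbinol, should secure this.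

Step 9
Reactants: 17 all-trans tetrahydrofuran ester
Product: 18 [(2S,3R,4S)-2-[4-(benzyloxy)-3-methoxyphenyl]-4-{(R)-[3,4-bis(benzyloxy)phenyl][(tert-butyldimethylsilyl)oxy]methyl}oxolan-3-yl]methanol
Conditions: LiAlH4, THF, 0 °C; quench with H2O, 15% NaOH, H2O
Reagents that add atoms: none
Why: Hydride reduction of the tert-butyl ester to the primary alcohol with LiAlH4, to which the silyl ether, the benzyl ethers and the ring are inert; no stereocenter is touched.

Step 10
Reactants: 18 silyl-protected primary alcohol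
Product: 19 (2S,3R,4S)-2-[4-(benzyloxy)-3-methoxyphenyl]-4-{(R)-[3,4-bis(benzyloxy)phenyl](hydroxy)methyl}-3-(hydroxymethyl)oxolane
Conditions: Bu4NF, THF, 0 °C → rt
Reagents that add atoms: none
Why: Fluoride-mediated desilylation of the secondary silyl ether, which leaves the benzyl ethers and the 2-aryl tetrahydrofuran intact.

Step 11
Reactants: 19 tribenzyl diol
Product: 20 (2S,3R,4S)-4-[(R)-(3,4-dihydroxyphenyl)(hydroxy)methyl]-2-(4-hydroxy-3-methoxyphenyl)-3-(hydroxymethyl)oxolane (CNP0197133.1)
Conditions: H2 (1 atm), 10% Pd/C, EtOAc, rt, stopped after uptake of three equivalents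
Reagents that add atoms: none
Why: Catalytic hydrogenolysis of the three aryl benzyl ethers, which under neutral conditions should cleave well before the benzylic C–O bonds of the 2-aryl tetrahydrofuran and of the carbinol.

**Compound list**
1 | 4-tert-butoxy-4-oxobutanoic acid (mono-tert-butyl succinate) | OC(=O)CCC(=O)OC(C)(C)C | starting material
2 | (R)-4-benzyl-1,3-oxazolidin-2-one | O=C1N[C@H](Cc2ccccc2)CO1 | starting material
3 | 4-tert-butoxy-4-oxobutanoic pivalic anhydride | CC(C)(C)C(=O)OC(=O)CCC(=O)OC(C)(C)C | intermediate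
4 | tert-butyl 4-[(4R)-4-benzyl-2-oxo-1,3-oxazolidin-3-yl]-4-oxobutanoate | CC(C)(C)OC(=O)CCC(=O)N1[C@H](Cc2ccccc2)COC1=O | intermediate
5 | 3,4-bis(benzyloxy)benzaldehyde | O=Cc1ccc(OCc2ccccc2)c(OCc2ccccc2)c1 | starting material
6 | Z-dibutylboron enolate of 4 | CCCCB(CCCC)O/C(=C\CC(=O)OC(C)(C)C)N1[C@H](Cc2ccccc2)COC1=O | intermediate
7 | dibutylboron aldolate of 8 | O=C([C@H](CC(=O)OC(C)(C)C)[C@@H](OB(CCCC)CCCC)c1ccc(OCc2ccccc2)c(OCc2ccccc2)c1)N1[C@H](Cc2ccccc2)COC1=O | intermediate
8 | tert-butyl (3R,4R)-3-{[(4R)-4-benzyl-2-oxo-1,3-oxazolidin-3-yl]carbonyl}-4-[3,4-bis(benzyloxy)phenyl]-4-hydroxybutanoate | O=C([C@H](CC(=O)OC(C)(C)C)[C@@H](O)c1ccc(OCc2ccccc2)c(OCc2ccccc2)c1)N1[C@H](Cc2ccccc2)COC1=O | intermediate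
9 | tert-butyl (3R,4R)-3-{[(4R)-4-benzyl-2-oxo-1,3-oxazolidin-3-yl]carbonyl}-4-[3,4-bis(benzyloxy)phenyl]-4-[(tert-butyldimethylsilyl)oxy]butanoate | O=C([C@H](CC(=O)OC(C)(C)C)[C@@H](O[Si](C)(C)C(C)(C)C)c1ccc(OCc2ccccc2)c(OCc2ccccc2)c1)N1[C@H](Cc2ccccc2)COC1=O | intermediate
10 | tert-butyl (3S,4R)-4-[3,4-bis(benzyloxy)phenyl]-4-[(tert-butyldimethylsilyl)oxy]-3-(hydroxymethyl)butanoate | OC[C@@H]([C@@H](O[Si](C)(C)C(C)(C)C)c1ccc(OCc2ccccc2)c(OCc2ccccc2)c1)CC(=O)OC(C)(C)C | intermediate
11 | [4-(benzyloxy)-3-methoxyphenyl]methanol | OCc1ccc(OCc2ccccc2)c(OC)c1 | starting material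
12 | 4-(benzyloxy)-3-methoxybenzyl 2,2,2-trichloroacetimidate | COc1cc(COC(=N)C(Cl)(Cl)Cl)ccc1OCc1ccccc1 | intermediate
13 | tert-butyl (3S,4R)-3-({[4-(benzyloxy)-3-methoxybenzyl]oxy}methyl)-4-[3,4-bis(benzyloxy)phenyl]-4-[(tert-butyldimethylsilyl)oxy]butanoate | COc1cc(COC[C@@H]([C@@H](O[Si](C)(C)C(C)(C)C)c2ccc(OCc3ccccc3)c(OCc3ccccc3)c2)CC(=O)OC(C)(C)C)ccc1OCc1ccccc1 | intermediate
14 | 2-(trifluoroacetyl) derivative of 13 (mixture at C2, keto and enol forms) | COc1cc(COC[C@@H]([C@@H](O[Si](C)(C)C(C)(C)C)c2ccc(OCc3ccccc3)c(OCc3ccccc3)c2)C(C(=O)C(F)(F)F)C(=O)OC(C)(C)C)ccc1OCc1ccccc1 | intermediate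
15 | tert-butyl (3S,4R)-3-({[4-(benzyloxy)-3-methoxybenzyl]oxy}methyl)-4-[3,4-bis(benzyloxy)phenyl]-4-[(tert-butyldimethylsilyl)oxy]-2-diazobutanoate | COc1cc(COC[C@@H]([C@@H](O[Si](C)(C)C(C)(C)C)c3ccc(OCc4ccccc4)c(OCc5ccccc5)c3)C(=[N+]=[N-])C(=O)OC(C)(C)C)ccc1OCc1ccccc1 | intermediate
16 | tert-butyl (2S,3R,4S)-2-[4-(benzyloxy)-3-methoxyphenyl]-4-{(R)-[3,4-bis(benzyloxy)phenyl][(tert-butyldimethylsilyl)oxy]methyl}oxolane-3-carboxylate (all-cis C3 epimer of 17) | COc1cc([C@H]2OC[C@@H]([C@@H](O[Si](C)(C)C(C)(C)C)c3ccc(OCc4ccccc4)c(OCc5ccccc5)c3)[C@H]2C(=O)OC(C)(C)C)ccc1OCc1ccccc1 | intermediate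
17 | tert-butyl (2S,3S,4S)-2-[4-(benzyloxy)-3-methoxyphenyl]-4-{(R)-[3,4-bis(benzyloxy)phenyl][(tert-butyldimethylsilyl)oxy]methyl}oxolane-3-carboxylate (all-trans) | COc1cc([C@H]2OC[C@@H]([C@@H](O[Si](C)(C)C(C)(C)C)c3ccc(OCc4ccccc4)c(OCc5ccccc5)c3)[C@@H]2C(=O)OC(C)(C)C)ccc1OCc1ccccc1 | intermediate
18 | [(2S,3R,4S)-2-[4-(benzyloxy)-3-methoxyphenyl]-4-{(R)-[3,4-bis(benzyloxy)phenyl][(tert-butyldimethylsilyl)oxy]methyl}oxolan-3-yl]methanol | COc1cc([C@H]2OC[C@@H]([C@@H](O[Si](C)(C)C(C)(C)C)c3ccc(OCc4ccccc4)c(OCc5ccccc5)c3)[C@@H]2CO)ccc1OCc1ccccc1 | intermediate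
19 | (2S,3R,4S)-2-[4-(benzyloxy)-3-methoxyphenyl]-4-{(R)-[3,4-bis(benzyloxy)phenyl](hydroxy)methyl}-3-(hydroxymethyl)oxolane | COc1cc([C@H]2OC[C@@H]([C@@H](O)c3ccc(OCc4ccccc4)c(OCc5ccccc5)c3)[C@@H]2CO)ccc1OCc1ccccc1 | intermediate
20 | (2S,3R,4S)-4-[(R)-(3,4-dihydroxyphenyl)(hydroxy)methyl]-2-(4-hydroxy-3-methoxyphenyl)-3-(hydroxymethyl)oxolane (CNP0197133.1) | COc1cc([C@H]2OC[C@@H]([C@@H](O)c3ccc(O)c(O)c3)[C@@H]2CO)ccc1O | target

**Count**
Total steps: 11. Longest linear sequence: 10 (steps 1–4 and 6–11; step 5 is a one-step side branch).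

**Steps most likely to fail**

Step 8 (key step). The 1,2-hydride migration from the tertiary C4–H to the carbene carbon may outrun insertion. Facial discrimination at C2 may also be poor and give the 2,4-trans ring, and the base treatment may open the ring by E1cB loss of O1 from the C3 enolate. The fallback closes the ring at O1–C2 by ionisation chemistry and not at C2–C3. It sets out from 10: silylation of the primary hydroxyl (Et3SiCl, imidazole, CH2Cl2) would give the triethylsilyl ether F1. Its lithium enolate (LiN(iPr)2, THF, −78 °C) would add to commercial 4-(benzyloxy)-3-methoxybenzaldehyde to give the β-hydroxy ester F2 as a mixture at the two new carbons. Pyridinium p-toluenesulfonate in MeOH would remove the triethylsilyl group to give the diol F3. Catalytic camphorsulfonic acid in CH2Cl2 would then ionise the para-alkoxybenzylic alcohol, and the primary hydroxyl would capture the cation (SN1 cycloetherification, reversible, hence thermodynamic control at C2). KOtBu equilibration at C3 as in step 8 brings the material back to the route at 17.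

Step 7. C-Trifluoroacetylation of the hindered, β-branched ester enolate may be incomplete, or the activated ester may decompose before diazo transfer takes place. The fallback replaces the acyl-cleaving diazo transfer by diazotisation of an amine and sets out from 13. The potassium enolate (KN(SiMe3)2, THF, −78 °C) would be azidated with 2,4,6-triisopropylbenzenesulfonyl azide and quenched with AcOH to give the α-azido ester F4. Staudinger reduction (PPh3, THF/H2O) would give the α-amino ester F5. Diazotisation with isoamyl nitrite and catalytic AcOH in warm CHCl3 returns to the route at 15.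

Step 6. The electron-rich imidate may rearrange or self-alkylate before it is captured, and the acid may trigger lactonisation of the γ-hydroxy ester or ionisation of the benzylic silyl ether. The fallback is a silver-assisted alkylation with a benzylic halide under non-acidic, alkoxide-free conditions and sets out from 11 and 10. PBr3 in Et2O at 0 °C would convert 11 into 4-(benzyloxy)-3-methoxybenzyl bromide F6. Ag2O in CH2Cl2 with 4 Å sieves would join F6 to alcohol 10, which returns to the route at 13.

**Further compounds**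
F1 | step 8 | tert-butyl (3S,4R)-4-[3,4-bis(benzyloxy)phenyl]-4-[(tert-butyldimethylsilyl)oxy]-3-{[(triethylsilyl)oxy]methyl}butanoate | CC[Si](CC)(CC)OC[C@@H]([C@@H](O[Si](C)(C)C(C)(C)C)c1ccc(OCc2ccccc2)c(OCc2ccccc2)c1)CC(=O)OC(C)(C)C
F2 | step 8 | tert-butyl (3S,4R)-2-{[4-(benzyloxy)-3-methoxyphenyl](hydroxy)methyl}-4-[3,4-bis(benzyloxy)phenyl]-4-[(tert-butyldimethylsilyl)oxy]-3-{[(triethylsilyl)oxy]methyl}butanoate (mixture at the two new carbons) | CC[Si](CC)(CC)OC[C@@H]([C@@H](O[Si](C)(C)C(C)(C)C)c1ccc(OCc2ccccc2)c(OCc2ccccc2)c1)C(C(O)c1ccc(OCc2ccccc2)c(OC)c1)C(=O)OC(C)(C)C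
F3 | step 8 | tert-butyl (3S,4R)-2-{[4-(benzyloxy)-3-methoxyphenyl](hydroxy)methyl}-4-[3,4-bis(benzyloxy)phenyl]-4-[(tert-butyldimethylsilyl)oxy]-3-(hydroxymethyl)butanoate (mixture at the two new carbons) | OC[C@@H]([C@@H](O[Si](C)(C)C(C)(C)C)c1ccc(OCc2ccccc2)c(OCc2ccccc2)c1)C(C(O)c1ccc(OCc2ccccc2)c(OC)c1)C(=O)OC(C)(C)C
F4 | step 7 | tert-butyl (3S,4R)-2-azido-3-({[4-(benzyloxy)-3-methoxybenzyl]oxy}methyl)-4-[3,4-bis(benzyloxy)phenyl]-4-[(tert-butyldimethylsilyl)oxy]butanoate (mixture at C2) | COc1cc(COC[C@@H]([C@@H](O[Si](C)(C)C(C)(C)C)c2ccc(OCc3ccccc3)c(OCc3ccccc3)c2)C(N=[N+]=[N-])C(=O)OC(C)(C)C)ccc1OCc1ccccc1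
F5 | step 7 | tert-butyl (3S,4R)-2-amino-3-({[4-(benzyloxy)-3-methoxybenzyl]oxy}methyl)-4-[3,4-bis(benzyloxy)phenyl]-4-[(tert-butyldimethylsilyl)oxy]butanoate (mixture at C2) | COc1cc(COC[C@@H]([C@@H](O[Si](C)(C)C(C)(C)C)c2ccc(OCc3ccccc3)c(OCc3ccccc3)c2)C(N)C(=O)OC(C)(C)C)ccc1OCc1ccccc1
F6 | step 6 | 4-(benzyloxy)-3-methoxybenzyl bromide | COc1cc(CBr)ccc1OCc1ccccc1
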